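Ring B is cut at its two most congested bonds, C9–C10 and C7–C8, which flank the methyl-bearing quaternary carbons C10 and C8. The core thus falls into a ring A aldehyde (C1–C7, C10) and an acyclic enal (C8, C9, C11–C14). In one iron-hydride operation the C1=C10 alkene becomes the tertiary C10 radical, which bonds to C9, and the resulting C8 enolate closes on the C7 aldehyde: one ring, two C–C bonds, four stereocentres. The precursors are an (S)-α-cyclogeranyl α-carbamoyloxy aldehyde and an (E)-2-methyl enal with a ketal-masked C13 ketone. Rings C and D follow by ketyl–vinyl sulfone cyclisation and ring-closing metathesis.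

Key step: step 7

Remarks before the route
- Numbering: ring A = C1–C5, C10; ring B = C5–C10; ring C = C8, C9, C11–C14; ring D = O, C13–C19. β is the face of the C10 methyl group and α the face of H5. Cb = C(O)N(i-Pr)2.
- Assumption: the lipase acetylates the (R)-alcohol faster. Should the sense be opposite, the acetate fraction is methanolysed (K2CO3, MeOH) to the same alcohol 3.
- O6 is carried as the Cb carbamate. This lets C6 be set by reagent control on the resolved alcohol, so nothing depends on 1,2-induction from C5, whose neighbours C4 and C10 are of similar size. No enantiopure, base-sensitive α-cyclocitral is handled. Unlike a silyl group, Cb cannot migrate to the O7 alkoxide formed in step 7.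
- O7 is removed directly after the key step, while C14 is still a formyl group. Once a C14=C15 alkene exists, the C7 radical would be homoallylic and prone to a 1,2-vinyl shift.
- In the target, O13 (α) and C15 (β) are trans-diequatorial on ring C. C15 is therefore activated by a removable sulfone, so C16 enters at the correct oxidation level. A C16 ester would lead to a strained trans-lactone, and its 1,4-diol closes to a tetrahydrofuran on activation.
- Ring D is closed at C17=C18 rather than by an eight-membered etherification of a tertiary alkoxide.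

Step 1
Reactants: 1 (±)-α-cyclocitral
Product: 2 (±)-α-cyclogeraniol
Conditions: NaBH4, MeOH, 0 °C
Reagents that add atoms: none
Why: Chemoselective 1,2-reduction of the aldehyde by borohydride runs cold and nearly neutral, so the β,γ-alkene does not slip into conjugation; the product is still racemic.

Step 2
Reactants: 2 (±)-α-cyclogeraniol
Product: 3 (S)-α-cyclogeraniol
Conditions: Burkholderia cepacia lipase (Amano PS), vinyl acetate, t-BuOMe, rt, stopped beyond half conversion; chromatography
Reagents that add atoms: none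
Why: Lipase-catalysed kinetic resolution (irreversible transesterification with an enol ester) acetylates the faster-reacting (R)-alcohol, which is removed by chromatography, leaving the (S)-alcohol and so fixing C5.

Step 3
Reactants: 3 (S)-α-cyclogeraniol
Product: 4 [(1S)-2,6,6-trimethylcyclohex-2-en-1-yl]methyl N,N-diisopropylcarbamate
Conditions: i-Pr2NC(O)Cl, pyridine, 90 °C
Reagents that add atoms: N,N-diisopropylcarbamoyl chloride, CC(C)N(C(C)C)C(=O)Cl
Why: Carbamoylation of a primary alcohol in hot pyridine is routine, touches no stereocentre, and installs both the directing group for step 4 and the O6 protecting group for the rest of the route.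

Step 4
Reactants: 4 [(1S)-2,6,6-trimethylcyclohex-2-en-1-yl]methyl N,N-diisopropylcarbamate
Product: 6 (1R)-2-oxo-1-[(1S)-2,6,6-trimethylcyclohex-2-en-1-yl]ethyl N,N-diisopropylcarbamate (fragment 1), via lithiated carbamate 5 (not isolated)
Conditions: s-BuLi, (−)-sparteine, Et2O, −78 °C; DMF, −78 °C; AcOH, −78 °C to rt
Reagents that add atoms: N,N-dimethylformamide, CN(C)C=O
Why: In this sparteine-mediated asymmetric α-lithiation of an O-alkyl carbamate the carbamate carbonyl guides s-BuLi/(−)-sparteine to the pro-S hydrogen at C6 and the configurationally stable organolithium 5 is formylated by DMF with retention, so C6 becomes R by reagent control and any (5R) material left from step 2 ends up as a separable diastereomer.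

Step 5
Reactants: 7 hex-5-en-2-one
Product: 8 2-(but-3-en-1-yl)-2-methyl-1,3-dioxolane
Conditions: HOCH2CH2OH, p-TsOH (cat.), toluene, reflux, Dean–Stark trap
Reagents that add atoms: ethane-1,2-diol, OCCO
Why: Acid-catalysed ketalisation with azeotropic removal of water leaves the terminal alkene untouched, and the ketal later keeps C13 out of the aldol.

Step 6
Reactants: 8 2-(but-3-en-1-yl)-2-methyl-1,3-dioxolane; 9 methacrolein
Product: 10 (E)-2-methyl-5-(2-methyl-1,3-dioxolan-2-yl)pent-2-enal (fragment 2)
Conditions: second-generation Hoveyda–Grubbs catalyst (H2IMes)Cl2Ru=CH(2-i-PrO-C6H4) (3 mol %), 9 (4 equiv), CH2Cl2, 40 °C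
Reagents that add atoms: none
Why: Olefin cross-metathesis of a terminal alkene with excess methacrolein, a partner that does not homodimerise, gives the trisubstituted enal as the thermodynamically preferred E isomer (formyl group trans to the chain).

Step 7
Reactants: 6 fragment 1; 10 fragment 2
Product: 13 6α-carbamoyloxy-7β-hydroxy-8α-formyl trans-decalin ketal, via C10 radical 11 (not isolated), via C8 iron enolate 12 (not isolated)
Conditions: Fe(acac)3 (30 mol %), PhSiH3 (2.5 equiv, slow addition), 10 (2.5 equiv), EtOH/ClCH2CH2Cl, 0 °C to rt, argon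
Reagents that add atoms: none
Why: Fe(acac)3 and PhSiH3 form an iron hydride that transfers a hydrogen atom to C1 of the electron-rich C1=C10 alkene of 6 (the electron-poor enal reacts more slowly), the nucleophilic tertiary radical 11 adds to C9 of 10, divalent iron reduces the α-formyl radical to enolate 12, which attacks the C7 aldehyde, and ethanol releases 13 while the silane regenerates the hydride. The closest known reaction type is the iron-hydride radical–polar crossover annulation of γ,δ-unsaturated aldehydes with enals and enones (Giese addition followed by aldol). Ring B closes by a 6-(enolexo)-exo-trig aldol through a chair. C10 is attacked on its α face, opposite the axial 4β-methyl group and trans to the equatorial C5 side chain, so its methyl group ends axial β and the decalin is trans, while at C9 the enal approaches with its C11 chain turned away from ring A, so this chain becomes equatorial (H9 α). At C8 allylic 1,3-strain keeps H9 in the enolate plane, which places the C8 methyl group anti to H9 (axial β) and the formyl group equatorial, and the iron-bridged chair puts O7 equatorial, trans to the equatorial O6 carbamate (C7 is erased in step 9). The step needs hydrogen-atom transfer to the ring alkene only (secured by alkene polarity and excess 10), aldol at C7 only (C13 is ketal-masked, so no five-membered closure) and no O6-to-O7 migration (the hindered carbamate does not move).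

Step 8
Reactants: 13 6α-carbamoyloxy-7β-hydroxy-8α-formyl trans-decalin ketal
Product: 14 O7-phenoxythiocarbonyl derivative of 13
Conditions: PhOC(S)Cl, pyridine, DMAP (cat.), CH2Cl2, 0 °C to rt
Reagents that add atoms: O-phenyl chlorothionoformate, S=C(Cl)Oc1ccccc1
Why: Acylation of the only free hydroxyl group with an aryl chlorothionoformate under mild amine conditions avoids the strong base of xanthate formation, which could trigger retro-aldol cleavage of the β-hydroxy aldehyde.

Step 9
Reactants: 14 O7-phenoxythiocarbonyl derivative of 13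
Product: 15 7-deoxy aldehyde (C7 = CH2)
Conditions: Bu3SnH, AIBN (cat.), (PhSe)2 (10 mol %), toluene, 80 °C
Reagents that add atoms: none
Why: In this Barton–McCombie deoxygenation the secondary C7 radical is quenched at once by PhSeH made in situ from (PhSe)2, which outruns a 1,2-formyl shift that is in any case disfavoured because the equatorial C8–C14 bond lies in the nodal plane of the radical; no remaining stereocentre is touched.

Step 10
Reactants: 15 7-deoxy aldehyde
Product: 17 C13 methyl ketone bearing the (E)-C14=C15 vinyl phenyl sulfone, via ketal vinyl sulfone 16 (not isolated)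
Conditions: (EtO)2P(O)CH2SO2Ph, NaH, THF, 0 to 50 °C; then 2 M HCl, rt
Reagents that add atoms: diethyl [(phenylsulfonyl)methyl]phosphonate, CCOP(=O)(CS(=O)(=O)c1ccccc1)OCC; water, O
Why: Horner–Wadsworth–Emmons olefination of the non-enolisable neopentyl aldehyde gives the E-vinyl sulfone, and aqueous acid in the same flask hydrolyses the dioxolane while carbamate and sulfone are inert.

Step 11
Reactants: 17 keto vinyl sulfone
Product: 19 tricyclic 13α-hydroxy-13β-methyl C15 phenyl sulfone, via samarium ketyl 18 (not isolated)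
Conditions: SmI2 (3 equiv), MeOH (4 equiv), THF, 0 °C
Reagents that add atoms: none
Why: In this ketyl–olefin cyclisation the C13 ketyl closes ring C by 6-exo-trig addition to C14 through a chair in which C15 and the bulky samarium-bound oxygen (held to a sulfonyl oxygen) are both equatorial, so H14 is α, O13 is α and the C13 methyl group is axial β.

Step 12
Reactants: 19 tricyclic hydroxy sulfone
Product: 21 C15-(2-methylallyl) hydroxy sulfone (C15 epimers), via dilithio species 20 (not isolated)
Conditions: n-BuLi (2.1 equiv), THF/DMPU, −78 to −20 °C; CH2=C(CH3)CH2Br, −78 to 0 °C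
Reagents that add atoms: 3-bromo-2-methylprop-1-ene, C=C(C)CBr
Why: In this alkylation of an α-sulfonyl carbanion the soft C15 carbanion of the O,C-dianion 20 is far more nucleophilic than the hindered tertiary lithium alkoxide, so the allylic bromide is taken up at carbon only, and the new C15 stereocentre is erased in step 13.

Step 13
Reactants: 21 C15-(2-methylallyl) hydroxy sulfone
Product: 22 13α-alcohol with the C15–C16–C17(CH3)=CH2 chain
Conditions: Mg, MeOH, 50 °C
Reagents that add atoms: none
Why: Reductive desulfonylation by electron transfer from magnesium in methanol cleaves the C15–S bond and leaves the isolated 1,1-disubstituted alkene, the tertiary alcohol and the carbamate untouched.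

Step 14
Reactants: 22 13α-alcohol with the C15–C16–C17(CH3)=CH2 chain
Product: 24 O13-allyl ether diene, via potassium alkoxide 23 (not isolated)
Conditions: KH, 18-crown-6 (cat.), THF, 0 °C; allyl bromide, 0 °C to rt
Reagents that add atoms: allyl bromide, C=CCBr
Why: In this Williamson etherification KH deprotonates the equatorial tertiary alcohol irreversibly and the crown-activated alkoxide 23 is alkylated by the unhindered, very reactive allyl bromide; the C13–O bond is not broken, so configuration is retained.

Step 15
Reactants: 24 O13-allyl ether diene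
Product: 25 (17Z)-oxocene 6α-carbamate
Conditions: second-generation Hoveyda–Grubbs catalyst (H2IMes)Cl2Ru=CH(2-i-PrO-C6H4) (10 mol %), 1,4-benzoquinone (20 mol %), toluene (1 mM), 80 °C
Reagents that add atoms: none
Why: In this ring-closing metathesis ruthenium loads on the monosubstituted allyl ether and closes on the 1,1-disubstituted alkene, helped by the gauche, trans-diequatorial O13 and C15 on rigid ring C, and the eight-membered ring accepts only the Z alkene.

Step 16
Reactants: 25 (17Z)-oxocene 6α-carbamate
Product: 26 target, (17Z)-13α,19-epoxycheilanth-17-en-6α-ol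
Conditions: LiAlH4, THF, reflux; aqueous NaOH work-up
Reagents that add atoms: none
Why: Hydride cleavage of the N,N-dialkylcarbamate (acyl C–O scission, retention at C6) frees the 6α-alcohol, and the dialkyl ether and trisubstituted alkene are inert to LiAlH4.

Compound list
1 | (±)-α-cyclocitral, 2,6,6-trimethylcyclohex-2-ene-1-carbaldehyde | O=CC1C(C)=CCCC1(C)C | starting material
2 | (±)-α-cyclogeraniol | OCC1C(C)=CCCC1(C)C | intermediate
3 | (S)-α-cyclogeraniol | OC[C@@H]1C(C)=CCCC1(C)C | intermediate
4 | [(1S)-2,6,6-trimethylcyclohex-2-en-1-yl]methyl N,N-diisopropylcarbamate | CC(C)N(C(C)C)C(=O)OC[C@@H]1C(C)=CCCC1(C)C | intermediate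
5 | (S)-α-lithiated carbamate (sparteine complex; Li on C6) | [Li][C@H](OC(=O)N(C(C)C)C(C)C)[C@@H]1C(C)=CCCC1(C)C | intermediate
6 | fragment 1, (1R)-2-oxo-1-[(1S)-2,6,6-trimethylcyclohex-2-en-1-yl]ethyl N,N-diisopropylcarbamate (C1–C7, C10; 5S, 6R) | O=C[C@H](OC(=O)N(C(C)C)C(C)C)[C@@H]1C(C)=CCCC1(C)C | intermediate
7 | hex-5-en-2-one | CC(=O)CCC=C | starting material
8 | 2-(but-3-en-1-yl)-2-methyl-1,3-dioxolane | C=CCCC1(C)OCCO1 | intermediate
9 | methacrolein | C=C(C)C=O | starting material
10 | fragment 2, (E)-2-methyl-5-(2-methyl-1,3-dioxolan-2-yl)pent-2-enal (C8, C9, C11–C14) | O=C/C(C)=C/CCC1(C)OCCO1 | intermediate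
11 | tertiary C10 radical from 6 (H added at C1; C5 and C6 unchanged) | O=C[C@H](OC(=O)N(C(C)C)C(C)C)[C@@H]1[C](C)CCCC1(C)C | intermediate
12 | C8 enolate after C9–C10 bond formation (iron-bound, drawn as the anion; H5 α, 10β-CH3, H9 α) | CC1(CC[C@@H](C(C)=C[O-])[C@@]2(C)CCCC(C)(C)[C@@H]2[C@@H](OC(=O)N(C(C)C)C(C)C)C=O)OCCO1 | intermediate
13 | trans-decalin: 4,4-dimethyl, H5 α, 6α-OCb, 7β-OH, 8β-CH3, 8α-CHO (C14), H9 α with equatorial 2-(2-methyl-1,3-dioxolan-2-yl)ethyl chain, 10β-CH3 | CC1(CC[C@@H]2[C@@]3(C)CCCC(C)(C)[C@@H]3[C@@H](OC(=O)N(C(C)C)C(C)C)[C@H](O)[C@@]2(C)C=O)OCCO1 | intermediate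
14 | 13 with O7 as O-phenyl thionocarbonate | CC1(CC[C@@H]2[C@@]3(C)CCCC(C)(C)[C@@H]3[C@@H](OC(=O)N(C(C)C)C(C)C)[C@H](OC(=S)Oc3ccccc3)[C@@]2(C)C=O)OCCO1 | intermediate
15 | 7-deoxy aldehyde (as 13, C7 = CH2) | CC1(CC[C@@H]2[C@@]3(C)CCCC(C)(C)[C@@H]3[C@@H](OC(=O)N(C(C)C)C(C)C)C[C@@]2(C)C=O)OCCO1 | intermediate
16 | (E)-C14=C15 vinyl phenyl sulfone, C13 still ketal | CC1(CC[C@@H]2[C@@]3(C)CCCC(C)(C)[C@@H]3[C@@H](OC(=O)N(C(C)C)C(C)C)C[C@@]2(C)/C=C/S(=O)(=O)c2ccccc2)OCCO1 | intermediate
17 | (E)-vinyl phenyl sulfone with free C13 methyl ketone | CC(=O)CC[C@@H]1[C@@]2(C)CCCC(C)(C)[C@@H]2[C@@H](OC(=O)N(C(C)C)C(C)C)C[C@@]1(C)/C=C/S(=O)(=O)c1ccccc1 | intermediate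
18 | C13 samarium ketyl of 17 | C[C](O[Sm](I)I)CC[C@@H]1[C@@]2(C)CCCC(C)(C)[C@@H]2[C@@H](OC(=O)N(C(C)C)C(C)C)C[C@@]1(C)/C=C/S(=O)(=O)c1ccccc1 | intermediate
19 | tricycle (rings A, B, C all trans): 13α-OH, 13β-CH3, H14 α, C15H2SO2Ph equatorial, 6α-OCb | O[C@@]1(C)CC[C@@H]2[C@@]3(C)CCCC(C)(C)[C@@H]3[C@@H](OC(=O)N(C(C)C)C(C)C)C[C@@]2(C)[C@@H]1CS(=O)(=O)c1ccccc1 | intermediate
20 | O13,C15-dilithio derivative of 19 | [Li]O[C@@]1(C)CC[C@@H]2[C@@]3(C)CCCC(C)(C)[C@@H]3[C@@H](OC(=O)N(C(C)C)C(C)C)C[C@@]2(C)[C@@H]1C([Li])S(=O)(=O)c1ccccc1 | intermediate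
21 | 19 carrying a 2-methylallyl group on C15 (C15 epimers) | O[C@@]1(C)CC[C@@H]2[C@@]3(C)CCCC(C)(C)[C@@H]3[C@@H](OC(=O)N(C(C)C)C(C)C)C[C@@]2(C)[C@@H]1C(CC(C)=C)S(=O)(=O)c1ccccc1 | intermediate
22 | desulfonylated 13α-alcohol, C14 chain CH2CH2C(CH3)=CH2 | O[C@@]1(C)CC[C@@H]2[C@@]3(C)CCCC(C)(C)[C@@H]3[C@@H](OC(=O)N(C(C)C)C(C)C)C[C@@]2(C)[C@@H]1CCC(C)=C | intermediate
23 | potassium alkoxide of 22 | [K+].[O-][C@@]1(C)CC[C@@H]2[C@@]3(C)CCCC(C)(C)[C@@H]3[C@@H](OC(=O)N(C(C)C)C(C)C)C[C@@]2(C)[C@@H]1CCC(C)=C | intermediate
24 | O13-allyl ether of 22 (diene) | C=CCO[C@@]1(C)CC[C@@H]2[C@@]3(C)CCCC(C)(C)[C@@H]3[C@@H](OC(=O)N(C(C)C)C(C)C)C[C@@]2(C)[C@@H]1CCC(C)=C | intermediate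
25 | tetracycle with (17Z)-oxocene ring D, 6α-OCb | C/C1=C/CO[C@@]2(C)CC[C@@H]3[C@@]4(C)CCCC(C)(C)[C@@H]4[C@@H](OC(=O)N(C(C)C)C(C)C)C[C@@]3(C)[C@@H]2CC1 | intermediate
26 | CNP0179324.1, (17Z)-13α,19-epoxycheilanth-17-en-6α-ol (H5 α, H9 α, H14 α, 8β-, 10β-, 13β-CH3) | C/C1=C/CO[C@@]2(C)CC[C@@H]3[C@@]4(C)CCCC(C)(C)[C@@H]4[C@@H](O)C[C@@]3(C)[C@@H]2CC1 | target

Total step count: 16. Longest linear sequence: 14 (steps 1–4 and 7–16).

Steps most likely to fail

1. Step 7. The slow addition of a tertiary radical to a β-substituted enal may let the enolate be protonated before it closes. The C7 aldehyde may also be reduced under the hydride conditions, or the aldol may show poor facial selectivity.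
 Fallback (from 6 and 10, back at 15): the two bond formations are separated.
 - Aldehyde 6 is reduced (NaBH4, MeOH) to (1R)-2-hydroxy-1-[(1S)-2,6,6-trimethylcyclohex-2-en-1-yl]ethyl N,N-diisopropylcarbamate F1.
 - F1 undergoes a plain iron-hydride reductive olefin coupling (Giese addition; Fe(acac)3, PhSiH3, EtOH) with 10 to give the open hydroxy aldehyde F2. Its C8 epimers are of no consequence.
 - Appel iodination (I2, PPh3, imidazole) gives the C7 iodide F3.
 - KOt-Bu in THF closes ring B by 6-exo-tet alkylation of the only possible enolate (C8), under the same allylic-strain control. This gives 15 directly, so steps 8 and 9 are skipped.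

2. Step 11. Ring closure may proceed through a chair with the ketyl oxygen axial, because either group on C13 must sit syn to the axial C8 methyl group. Methyl and oxygen would then be interchanged at C13.
 Fallback (from 17, back at 19): C13 is set on the finished ring C instead of during closure.
 - The cyclisation is run without regard to C13, and the 13-epimeric carbinol F4 (13β-OH, axial) is collected.
 - F4 is dehydrated (SOCl2, pyridine, 0 °C; anti elimination with H12 α) to the 12-ene sulfone F5.
 - Mukaiyama hydration (Mn(dpm)3 cat., PhSiH3, O2, i-PrOH; then P(OEt)3) forms the planar C13 radical. It is oxygenated from the open α face because the β face is blocked by the axial C8 methyl group.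

3. Step 15. Closure onto the 1,1-disubstituted alkene may be slower than oligomerisation or than isomerisation of the allyl ether to an enol ether.
 Fallback (from 24, back at 25): the C17=C18 bond is made by carbonyl coupling.
 - Ozonolysis of both terminal alkenes (O3, CH2Cl2, −78 °C; Me2S) gives the C17 methyl ketone/C18 aldehyde F6.
 - An intramolecular McMurry coupling (TiCl3(DME)1.5, Zn(Cu), DME, reflux, slow addition) joins C17 and C18. The ring size again allows only the Z alkene.

Further compounds
F1 | step 7 | (1R)-2-hydroxy-1-[(1S)-2,6,6-trimethylcyclohex-2-en-1-yl]ethyl N,N-diisopropylcarbamate | OC[C@H](OC(=O)N(C(C)C)C(C)C)[C@@H]1C(C)=CCCC1(C)C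
F2 | step 7 | open hydroxy aldehyde (C9–C10 bond made, C7 = CH2OH, C8 epimers) | CC1(CC[C@@H](C(C)C=O)[C@@]2(C)CCCC(C)(C)[C@@H]2[C@@H](OC(=O)N(C(C)C)C(C)C)CO)OCCO1
F3 | step 7 | C7 iodide of F2 | CC1(CC[C@@H](C(C)C=O)[C@@]2(C)CCCC(C)(C)[C@@H]2[C@@H](OC(=O)N(C(C)C)C(C)C)CI)OCCO1
F4 | step 11 | 13-epimer of 19 (13β-OH, 13α-CH3) | O[C@]1(C)CC[C@@H]2[C@@]3(C)CCCC(C)(C)[C@@H]3[C@@H](OC(=O)N(C(C)C)C(C)C)C[C@@]2(C)[C@@H]1CS(=O)(=O)c1ccccc1
F5 | step 11 | 12-ene sulfone (C12=C13) | CC1=CC[C@@H]2[C@@]3(C)CCCC(C)(C)[C@@H]3[C@@H](OC(=O)N(C(C)C)C(C)C)C[C@@]2(C)[C@@H]1CS(=O)(=O)c1ccccc1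
F6 | step 15 | C17 methyl ketone/C18 aldehyde | O=CCO[C@@]1(C)CC[C@@H]2[C@@]3(C)CCCC(C)(C)[C@@H]3[C@@H](OC(=O)N(C(C)C)C(C)C)C[C@@]2(C)[C@@H]1CCC(C)=O
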